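**Assumption:** Chiricanine C has no stereocentre and is achiral, so "single enantiomer" is taken to mean the (E)-alkene isomer as drawn.

## Retrosynthetic overview
1. The free phenol is unmasked last from its MOM ether; MOM is also the directing group for the C4 prenylation.
2. C4–prenyl (between OMe and OMOM) comes from directed ortho-metalation; C2–prenyl comes from Br/Li exchange of a C2 bromide, then Cu-mediated allylation.
3. The (E)-stilbene comes from a Horner–Wadsworth–Emmons reaction of the aryl aldehyde with diethyl benzylphosphonate.
4. The C2 bromide comes from para-selective bromination of 3-hydroxy-5-methoxybenzaldehyde, which already carries the OMe/OH differentiation.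
5. No ring is constructed; both benzene rings are purchased.

## Route

**Step 1**
Reactants: 1 (3-hydroxy-5-methoxybenzaldehyde), 2 (N-bromosuccinimide)
Product: 3 (2-bromo-5-hydroxy-3-methoxybenzaldehyde; Br between CHO and OMe, para to OH)
Conditions: NBS (1.0 equiv), MeCN, −20 → 0 °C, dark
Reagents that add atoms: NBS, O=C1CCC(=O)N1Br
Why: Electrophilic aromatic bromination; in a polar, non-basic medium the free phenol is the dominant activator and directs para, which is C2 (also ortho to OMe), as 3-hydroxybenzaldehyde does.

**Step 2**
Reactants: 3, 4 (chloromethyl methyl ether, MOMCl)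
Product: 5 (2-bromo-3-methoxy-5-(methoxymethoxy)benzaldehyde)
Conditions: MOMCl, i-Pr2NEt, CH2Cl2, 0 °C → rt
Reagents that add atoms: MOMCl, COCCl
Why: Phenol O-alkylation (MOM protection); the aldehyde and aryl bromide are inert, and MOM is needed later as the ortho-director.

**Step 3**
Reactants: 5, 6 (diethyl benzylphosphonate)
Product: 7 ((E)-2-bromo-3-methoxy-5-(methoxymethoxy)stilbene)
Conditions: (EtO)2P(O)CH2Ph, KOt-Bu, THF, 0 °C → rt
Reagents that add atoms: diethyl benzylphosphonate, CCOP(=O)(Cc1ccccc1)OCC
Why: Horner–Wadsworth–Emmons olefination; benzyl phosphonates with aryl aldehydes give the thermodynamic (E)-stilbene (typically >20:1), and MOM and ArBr tolerate the base.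

**Step 4**
Reactants: 7, 8 (prenyl bromide, 1-bromo-3-methylbut-2-ene)
Product: 9 ((E)-3-methoxy-5-(methoxymethoxy)-2-(3-methylbut-2-en-1-yl)stilbene)
Conditions: n-BuLi (1.05 equiv), THF, −78 °C, 15 min; CuBr·SMe2 (1.1 equiv), −78 → −40 °C; prenyl bromide, −78 °C → rt
Reagents that add atoms: prenyl bromide, CC(C)=CCBr
Why: Br/Li exchange at −78 °C is much faster than any addition to the stilbene; the aryl copper species then allylates prenyl bromide at the primary carbon (SN2, linear prenyl), fixing C2 regiochemistry through the bromide.

**Step 5**
Reactants: 9, 8 (prenyl bromide)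
Product: 10 ((E)-3-methoxy-5-(methoxymethoxy)-2,4-bis(3-methylbut-2-en-1-yl)stilbene)
Conditions: n-BuLi (1.3 equiv), Et2O (no TMEDA), 0 °C → rt, 1–2 h; then THF, CuBr·SMe2, −78 °C; prenyl bromide, −78 °C → rt
Reagents that add atoms: prenyl bromide, CC(C)=CCBr
Why: Directed ortho-metalation; C4–H is the only site flanked by two cooperating O-directors (OMe and OMOM), so it is lithiated selectively, and Et2O without amine additive suppresses carbolithiation of the stilbene; Cu-mediated allylation follows as in Step 4.

**Step 6**
Reactants: 10
Product: 11 (chiricanine C; 3-methoxy-2,4-bis(3-methylbut-2-en-1-yl)-5-[(E)-2-phenylethenyl]phenol)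
Conditions: 3 M aq HCl, MeOH, rt → 40 °C (monitor; stop at full conversion)
Reagents that add atoms: none
Why: Acetal hydrolysis of the aryl MOM ether under mild protic acid; the methyl ether, the E-alkene and the trisubstituted prenyl alkenes survive short exposure at or near room temperature.

## Compound list
1 | 3-hydroxy-5-methoxybenzaldehyde | COc1cc(O)cc(C=O)c1 | starting material
2 | N-bromosuccinimide | O=C1CCC(=O)N1Br | starting material (reagent)
3 | 2-bromo-5-hydroxy-3-methoxybenzaldehyde | COc1cc(O)cc(C=O)c1Br | intermediate
4 | chloromethyl methyl ether | COCCl | starting material (reagent)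
5 | 2-bromo-3-methoxy-5-(methoxymethoxy)benzaldehyde | COCOc1cc(OC)c(Br)c(C=O)c1 | intermediate
6 | diethyl benzylphosphonate | CCOP(=O)(Cc1ccccc1)OCC | starting material
7 | (E)-2-bromo-3-methoxy-5-(methoxymethoxy)stilbene | COCOc1cc(OC)c(Br)c(/C=C/c2ccccc2)c1 | intermediate
8 | prenyl bromide (1-bromo-3-methylbut-2-ene) | CC(C)=CCBr | starting material
9 | (E)-3-methoxy-5-(methoxymethoxy)-2-prenylstilbene | COCOc1cc(OC)c(CC=C(C)C)c(/C=C/c2ccccc2)c1 | intermediate
10 | (E)-3-methoxy-5-(methoxymethoxy)-2,4-diprenylstilbene | COCOc1cc(/C=C/c2ccccc2)c(CC=C(C)C)c(OC)c1CC=C(C)C | intermediate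
11 | chiricanine C | COc1c(CC=C(C)C)c(O)cc(/C=C/c2ccccc2)c1CC=C(C)C | target

## Summary
Total steps: 6. Longest linear sequence: 6 (fully linear from compound 1).

Three steps most likely to fail, each with a fallback that changes the approach:

1. **Step 1 (bromination regioselectivity).** C6 (para to OMe) and C4 are also activated, and over-bromination is possible. Fallback: silylate 1 as its TIPS ether first, so the bulky OSi group shields both of its ortho positions (C4, C6) and bromination is forced to C2; then exchange TIPS for MOM (TBAF, then MOMCl) to rejoin at 5. This costs two extra steps.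

2. **Step 5 (n-BuLi on a prenylated stilbene).** Carbolithiation of the stilbene C=C or deprotonation of the benzylic/allylic CH2 of the C2 prenyl could compete with ortho-metalation. Fallback: keep C1 as the aldehyde dimethyl acetal through both organolithium steps. That means acetalising 5, running the Br/Li prenylation and the ortho-metalation prenylation on the acetal, then one acid step to release both CHO and ArOH. The HWE with 6 becomes the last step, run on the free hydroxy-aldehyde with at least 2 equiv base (7 steps total).

3. **Step 6 (acidic MOM removal next to an ortho-prenyl phenol).** The freed phenol can cyclise onto the C4 prenyl group to give a 2,2-dimethylchroman, or HCl/MeOH can add to the prenyl alkenes. Fallback: carry O5 as a SEM ether instead of MOM (installed in Step 2 with SEMCl). It is an equally good ortho-director and is removed at the end with fluoride (TBAF or CsF, warm), so the final step is non-acidic.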